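The pyranone (C ring) is cut at C3–C4 and O1–C8a. The A ring carries oxygen at C5, C7 and C8a, each ortho or para to C4a, the carbon that holds the C4 carbonyl; a 2,4,6-trifluorobenzoyl group has exactly this pattern, with fluorine as leaving group. One pot therefore acylates the enolate of an aryl 4-methylpentyl ketone (B ring, C2, C3 and the 3-methylbutyl chain) and closes the C ring by intramolecular SNAr, leaving C5–F and C7–F for later exchange. The ketone carries the B-ring oxygens as benzyl ethers, so that benzyl alkoxide exchange and one neutral hydrogenolysis finish the synthesis.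

Key step: step 3

Remark: asplenetin has no stereocentre, so no enantiomer has to be controlled; the stereocentres that appear on the way (in 4 and 8) are racemic and are removed again.
Remark: 3,4,5-tris(benzyloxy)benzaldehyde is assumed to be bought as a catalogue compound.

Step 1
Reactants: 1 1-bromo-4-methylpentane; 2 3,4,5-tris(benzyloxy)benzaldehyde
Product: 4 5-methyl-1-[3,4,5-tris(benzyloxy)phenyl]hexan-1-ol (racemic), via 4-methylpentylmagnesium bromide 3 (not isolated)
Conditions: Mg, THF, 40 °C; then 2, THF, 0 °C→rt; aq. NH4Cl
Reagents that add atoms: none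
Why: Grignard formation and 1,2-addition of the primary alkylmagnesium bromide to a non-enolisable aromatic aldehyde is textbook chemistry that the benzyl ethers tolerate; the carbinol centre forms without control (racemic) and is erased by the oxidation in step 2.

Step 2
Reactants: 4 5-methyl-1-[3,4,5-tris(benzyloxy)phenyl]hexan-1-ol
Product: 5 5-methyl-1-[3,4,5-tris(benzyloxy)phenyl]hexan-1-one
Conditions: Dess–Martin periodinane, CH2Cl2, rt
Reagents that add atoms: none
Why: Dess–Martin oxidation of a secondary benzylic alcohol to the aryl ketone runs under near-neutral conditions at room temperature and should leave the benzyl ethers and the electron-rich ring untouched.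

Step 3
Reactants: 5 5-methyl-1-[3,4,5-tris(benzyloxy)phenyl]hexan-1-one (2.0 equiv); 6 2,4,6-trifluorobenzoyl chloride (1.0 equiv)
Product: 9 5,7-difluoro-3-(3-methylbutyl)-2-[3,4,5-tris(benzyloxy)phenyl]-4H-chromen-4-one, via lithium enolate 7 (not isolated), via trifluorophenyl diketone 8 (not isolated)
Conditions: LiHMDS (2.05 equiv), toluene, 0 °C; then 6, 0 °C→rt; then DMF, 70 °C
Reagents that add atoms: none
Why: The Z-lithium enolate 7 attacks the acid chloride at carbon (Claisen-type acylation, C3–C4), and the second equivalent of 7 deprotonates the resulting 2-alkyl-1,3-diketone 8, returning one equivalent of ketone 5 for recovery. On warming with DMF, which loosens the lithium chelate, the enolate oxygen on the B-ring side adds to an ortho C–F carbon (C8a); the Meisenheimer adduct is stabilised by the C4 carbonyl on C4a and inductively by the two remaining fluorines, and loss of fluoride as LiF makes O1–C8a. The closest known reaction type is the one-pot enolate acylation and intramolecular SNAr of o-fluorobenzoyl chlorides with ketone or β-keto ester enolates, which gives chromones and 4-quinolones. The pyranone closes as a six-membered ring by a 6-endo-type addition–elimination, the attacked C4a=C8a bond lying inside the new ring; closure through the other oxygen or through C3 would give four-membered rings and is not accessible. No stereocentre is formed, and the one in 8 disappears on enolisation. The step needs C- over O-acylation, which the tight lithium enolate in toluene favours and which excess enolate repairs by taking the acyl group from any enol ester; no site selection on the arene is needed because the two ortho fluorines of 6 are equivalent by symmetry.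

Step 4
Reactants: 9 5,7-difluoro-3-(3-methylbutyl)-2-[3,4,5-tris(benzyloxy)phenyl]-4H-chromen-4-one
Product: 11 5,7-bis(benzyloxy)-3-(3-methylbutyl)-2-[3,4,5-tris(benzyloxy)phenyl]-4H-chromen-4-one, via 7-benzyloxy-5-fluorochromone 10 (not isolated)
Conditions: BnOH (3 equiv), NaH (2.6 equiv), THF, 0 °C; then 9, THF–DMF, rt→50 °C
Reagents that add atoms: benzyl alcohol, OCc1ccccc1
Why: Two successive SNAr displacements by sodium benzyloxide should occur because C7–F is para and C5–F ortho to C4a, which bears the C4 carbonyl, and the benzyloxy group that enters first (expected at the less hindered C7) is meta to the remaining fluorine and hardly slows the second exchange; if C5 reacts first, the isomeric monoether leads to the same product 11.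

Step 5
Reactants: 11 5,7-bis(benzyloxy)-3-(3-methylbutyl)-2-[3,4,5-tris(benzyloxy)phenyl]-4H-chromen-4-one
Product: 12 asplenetin, 5,7-dihydroxy-3-(3-methylbutyl)-2-(3,4,5-trihydroxyphenyl)-4H-chromen-4-one
Conditions: H2 (1 atm), 10% Pd/C, THF–MeOH, rt
Reagents that add atoms: none
Why: Catalytic hydrogenolysis of the five aryl benzyl ethers over palladium is the standard neutral deprotection of polyphenolic flavones, should leave the tetrasubstituted C2=C3 bond of the vinylogous ester and the arenes intact at 1 atm and room temperature, and releases only toluene, so the air-sensitive pyrogallol can be isolated by filtration and evaporation under inert gas.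

Compound list
1 | 1-bromo-4-methylpentane | CC(C)CCCBr | starting material
2 | 3,4,5-tris(benzyloxy)benzaldehyde | O=Cc1cc(OCc2ccccc2)c(OCc2ccccc2)c(OCc2ccccc2)c1 | starting material
3 | 4-methylpentylmagnesium bromide | CC(C)CCC[Mg]Br | intermediate
4 | 5-methyl-1-[3,4,5-tris(benzyloxy)phenyl]hexan-1-ol (racemic) | CC(C)CCCC(O)c1cc(OCc2ccccc2)c(OCc2ccccc2)c(OCc2ccccc2)c1 | intermediate
5 | 5-methyl-1-[3,4,5-tris(benzyloxy)phenyl]hexan-1-one | CC(C)CCCC(=O)c1cc(OCc2ccccc2)c(OCc2ccccc2)c(OCc2ccccc2)c1 | intermediate
6 | 2,4,6-trifluorobenzoyl chloride | O=C(Cl)c1c(F)cc(F)cc1F | starting material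
7 | lithium (Z)-5-methyl-1-[3,4,5-tris(benzyloxy)phenyl]hex-1-en-1-olate | CC(C)CC/C=C(\O[Li])c1cc(OCc2ccccc2)c(OCc2ccccc2)c(OCc2ccccc2)c1 | intermediate
8 | 2-(3-methylbutyl)-1-[3,4,5-tris(benzyloxy)phenyl]-3-(2,4,6-trifluorophenyl)propane-1,3-dione (racemic, enolisable; present in the flask as its lithium enolate) | CC(C)CCC(C(=O)c1c(F)cc(F)cc1F)C(=O)c1cc(OCc2ccccc2)c(OCc2ccccc2)c(OCc2ccccc2)c1 | intermediate
9 | 5,7-difluoro-3-(3-methylbutyl)-2-[3,4,5-tris(benzyloxy)phenyl]-4H-chromen-4-one | CC(C)CCc1c(-c2cc(OCc3ccccc3)c(OCc3ccccc3)c(OCc3ccccc3)c2)oc2cc(F)cc(F)c2c1=O | intermediate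
10 | 7-(benzyloxy)-5-fluoro-3-(3-methylbutyl)-2-[3,4,5-tris(benzyloxy)phenyl]-4H-chromen-4-one | CC(C)CCc1c(-c2cc(OCc3ccccc3)c(OCc3ccccc3)c(OCc3ccccc3)c2)oc2cc(OCc3ccccc3)cc(F)c2c1=O | intermediate
11 | 5,7-bis(benzyloxy)-3-(3-methylbutyl)-2-[3,4,5-tris(benzyloxy)phenyl]-4H-chromen-4-one | CC(C)CCc1c(-c2cc(OCc3ccccc3)c(OCc3ccccc3)c(OCc3ccccc3)c2)oc2cc(OCc3ccccc3)cc(OCc3ccccc3)c2c1=O | intermediate
12 | asplenetin, 5,7-dihydroxy-3-(3-methylbutyl)-2-(3,4,5-trihydroxyphenyl)-4H-chromen-4-one (achiral) | CC(C)CCc1c(-c2cc(O)c(O)c(O)c2)oc2cc(O)cc(O)c2c1=O | target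

Total step count: 5. Longest linear sequence: 5 steps (1 or 2 → 4 → 5 → 9 → 11 → 12); the acid chloride 6 is bought.

Steps most likely to fail

Step 3. The enolate may be acylated at oxygen faster than at carbon, or the chelated lithium diketonate may close too slowly and suffer retro-Claisen cleavage on prolonged heating. The fallback sets out from ketone 5 and replaces the acyl chloride by an aldehyde, which can only react at carbon. The enolate of 5 (LDA, THF, −78 °C) is added to commercial 2,4,6-trifluorobenzaldehyde to give the aldol 3-hydroxy-2-(3-methylbutyl)-1-[3,4,5-tris(benzyloxy)phenyl]-3-(2,4,6-trifluorophenyl)propan-1-one F1 as a mixture of diastereomers. Dess–Martin oxidation should convert it into diketone 8, now isolated. Ring closure is then run as a separate SNAr with K2CO3 in DMF at about 70 °C, where the potassium diketonate is not a tight chelate. The fallback comes back to the route at 9.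

Step 4. The exchange may stall after the first fluoride, leaving the C5–F beside the carbonyl, or the alkoxide may add to C2 and open the pyranone. The fallback sets out from 9 and changes the nucleophile and the protecting-group plan. Sodium methoxide in MeOH–THF at 60 °C, smaller and usable in large excess, should give 5,7-dimethoxy-3-(3-methylbutyl)-2-[3,4,5-tris(benzyloxy)phenyl]-4H-chromen-4-one F2. Hydrogenolysis (H2, Pd/C) then frees the B ring to give 5,7-dimethoxy-3-(3-methylbutyl)-2-(3,4,5-trihydroxyphenyl)-4H-chromen-4-one F3. BBr3 in CH2Cl2 (−78 °C→rt) cleaves the two remaining methyl ethers, the C5 ether being assisted by chelation to the C4 carbonyl. The fallback comes back to the route at the target 12.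

Step 5. Hydrogenation may run on into the C2=C3 bond of the pyranone, or debenzylation may stop at partly protected stages through low solubility or fouling of the catalyst by the polyphenol. The fallback sets out from 11 and replaces the reductive cleavage by a Lewis-acid dealkylation: BCl3 with pentamethylbenzene as benzyl-cation scavenger in CH2Cl2 at −78 °C→0 °C, a known mild cleavage of aryl benzyl ethers that cannot reduce the chromone. It gives the target 12 directly and makes no new compound (F0).

Further compounds
F1 | step 3 | 3-hydroxy-2-(3-methylbutyl)-1-[3,4,5-tris(benzyloxy)phenyl]-3-(2,4,6-trifluorophenyl)propan-1-one (racemic mixture of diastereomers) | CC(C)CCC(C(O)c1c(F)cc(F)cc1F)C(=O)c1cc(OCc2ccccc2)c(OCc2ccccc2)c(OCc2ccccc2)c1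
F2 | step 4 | 5,7-dimethoxy-3-(3-methylbutyl)-2-[3,4,5-tris(benzyloxy)phenyl]-4H-chromen-4-one | CC(C)CCc1c(-c2cc(OCc3ccccc3)c(OCc3ccccc3)c(OCc3ccccc3)c2)oc2cc(OC)cc(OC)c2c1=O
F3 | step 4 | 5,7-dimethoxy-3-(3-methylbutyl)-2-(3,4,5-trihydroxyphenyl)-4H-chromen-4-one | CC(C)CCc1c(-c2cc(O)c(O)c(O)c2)oc2cc(OC)cc(OC)c2c1=O
F0 | step 5 | none | none
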